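C1 is the bridgehead that carries prenyl, C2–C3–C4 the enolised diketone bridge (aroyl on C3), C5 the bridgehead that carries lavandulyl, C6 the ring CH2, C7 the CH with prenyl, C8 the CMe2 carbon and C9 the one-carbon ketone bridge; ring A = C1-C2-C3-C4-C5-C9, ring B = C1-C9-C5-C6-C7-C8.
Enabling feature: the C9 carbonyl sits between the quaternary bridgeheads C1 and C5, and C1 adjoins quaternary C8. C9, C1, C8 and C7 can therefore be carried as a cyclobutanone that already holds the crowded C1–C8 bond, and its strained C9–C7 bond can take up the C5=C6 alkene.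
Cuts, in retrosynthetic order: C3–C(aroyl); C9–C5 and C6–C7 together (both six-membered rings, back to cyclobutanone 17); C1–prenyl; C1–C2; C7–prenyl; in the side chain C5–CH2(lavandulyl) and C5=C6.
Forward: (R)-lavandulol is grown into dienoic acid 8 (C2 to C6 plus lavandulyl) and 3,3-dimethylcyclobutanone into ketone 14. Acylation and then prenylation at C1 give 17. The four-membered ring is bought, rings A and B arise together in step 11, and C3 aroylation plus one hydrolysis finish the route.
Stereochemistry: the side-chain centre comes from (R)-lavandulol, C7 from a RAMP-hydrazone alkylation, and C1 from alkylation anti to the C7 prenyl group. C5 is relayed from C1 by the geometry of the bridge, and C7 is retained through the C–C activation, which leaves its prenyl group endo (syn to C2–C4).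

Key step: step 11

Assumption: (R)-lavandulol, RAMP and 3,3-dimethylcyclobutanone are taken as catalogue compounds, and the target is written as its C4-enol tautomer, which equilibrates freely with the C2-enol form.

Step 1
Reactants: 1 (R)-lavandulol
Product: 2 (R)-lavandulyl iodide [(3R)-3-(iodomethyl)-2,6-dimethylhepta-1,5-diene]
Conditions: I2, PPh3, imidazole, CH2Cl2, 0 °C to rt
Reagents that add atoms: iodine, II
Why: Appel-type iodination replaces the primary hydroxyl group by SN2 at CH2, so the neighbouring allylic stereocentre is not touched.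

Step 2
Reactants: 3 methyl acetoacetate; 2 (R)-lavandulyl iodide
Product: 4 methyl (6R)-9-methyl-3-oxo-6-(prop-1-en-2-yl)dec-8-enoate
Conditions: 3, NaH then n-BuLi, THF, 0 °C; 2, 0 °C to rt; 1 M HCl
Reagents that add atoms: none
Why: γ-Alkylation of the acetoacetate dianion, in which the terminal carbanion is by far the more nucleophilic site and primary iodides are standard partners, makes the C5–CH2(lavandulyl) bond.

Step 3
Reactants: 4 methyl (6R)-9-methyl-3-oxo-6-(prop-1-en-2-yl)dec-8-enoate
Product: 6 5-[(2S)-5-methyl-2-(prop-1-en-2-yl)hex-4-en-1-yl]oxane-2,4-dione (both epimers at ring C5), via hydroxymethyl keto ester 5 (not isolated)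
Conditions: LiN(i-Pr)2 (2.2 equiv), THF, −78 to 0 °C; HCHO (gas, from cracked paraformaldehyde), −78 °C; 1 M NaOH, rt; HCl to pH 2
Reagents that add atoms: formaldehyde, C=O
Why: A second dianion again exposes the γ-carbon (C5), its aldol addition to formaldehyde brings in C6, and saponification then acidification closes the δ-lactone as in the classical dihydropyranone synthesis; the centre formed at C5 is a mixture that step 5 erases.

Step 4
Reactants: 6 5-substituted oxane-2,4-dione
Product: 7 4-methoxy-5-[(2S)-5-methyl-2-(prop-1-en-2-yl)hex-4-en-1-yl]-5,6-dihydro-2H-pyran-2-one (both epimers at ring C5)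
Conditions: Me2SO4, K2CO3, acetone, rt
Reagents that add atoms: dimethyl sulfate, COS(=O)(=O)OC
Why: O-Methylation of a cyclic β-keto lactone with Me2SO4/K2CO3 is the standard entry to 4-methoxy-5,6-dihydropyran-2-ones, and the ring holds C2 and C5 cis on the C3=C4 double bond.

Step 5
Reactants: 7 4-methoxy-5-substituted 5,6-dihydro-2H-pyran-2-one
Product: 8 (2E,6S)-3-methoxy-9-methyl-4-methylidene-6-(prop-1-en-2-yl)deca-2,8-dienoic acid
Conditions: LiN(SiMe3)2 (1.3 equiv), THF, −78 to 0 °C; cold 1 M HCl
Reagents that add atoms: none
Why: Vinylogous E1cB elimination, the known base-induced opening of 4-methoxy-5,6-dihydropyran-2-ones to 3-methoxydienoic acids, removes H-5 and expels the carboxylate from C6; this creates C5=C6 and keeps the ring-derived C3=C4 geometry, which is also the more stable one.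

Step 6
Reactants: 9 3,3-dimethylcyclobutanone; 10 RAMP [(2R)-1-amino-2-(methoxymethyl)pyrrolidine]
Product: 11 (2R)-N-(3,3-dimethylcyclobutylidene)-2-(methoxymethyl)pyrrolidin-1-amine
Conditions: neat, MS 4 Å, 60 °C
Reagents that add atoms: none
Why: Hydrazone condensation, the first stage of the Enders hydrazone method, is easy on the strained and therefore very electrophilic ketone.

Step 7
Reactants: 11 RAMP hydrazone of 3,3-dimethylcyclobutanone; 12 prenyl bromide (1-bromo-3-methylbut-2-ene)
Product: 13 (2R)-N-[(2S)-3,3-dimethyl-2-(3-methylbut-2-en-1-yl)cyclobutylidene]-2-(methoxymethyl)pyrrolidin-1-amine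
Conditions: LiN(i-Pr)2, THF, 0 °C; 12, −95 °C to rt
Reagents that add atoms: none
Why: Enders RAMP-hydrazone alkylation, in which the lithium azaenolate is chelated by the methoxy arm and the allylic bromide enters on the open face; by the established sense of induction RAMP gives the (S) centre that becomes C7.

Step 8
Reactants: 13 alkylated RAMP hydrazone
Product: 14 (2S)-3,3-dimethyl-2-(3-methylbut-2-en-1-yl)cyclobutan-1-one
Conditions: saturated aq. (CO2H)2, Et2O, rt
Reagents that add atoms: water, O
Why: Two-phase hydrolysis with oxalic acid is the mild, epimerisation-free hydrazone cleavage; unlike ozonolysis it spares the prenyl alkene, and it returns the auxiliary.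

Step 9
Reactants: 8 (2E,6S)-dienoic acid; 14 (2S)-3,3-dimethyl-2-prenylcyclobutanone
Product: 16 (4S)-2-[(2E,6S)-3-methoxy-9-methyl-4-methylidene-6-(prop-1-en-2-yl)deca-2,8-dienoyl]-3,3-dimethyl-4-(3-methylbut-2-en-1-yl)cyclobutan-1-one (keto–enol mixture; ring C2 = C1 undefined), via dienoyl chloride 15 (not isolated)
Conditions: 8, Me2C=C(Cl)NMe2, CH2Cl2, 0 °C; cannulated into 14 (2 equiv), LiN(SiMe3)2 (2 equiv), toluene, −78 to 0 °C; 1 M HCl
Reagents that add atoms: none
Why: Crossed Claisen C-acylation of a preformed lithium enolate with an acid chloride in toluene: kinetic deprotonation takes the CH2 (C1) and not the substituted C7, the acid chloride is made under neutral conditions and has no α-hydrogen for a ketene pathway, and the second equivalent of enolate takes up the acidic proton of 16 so that C7 stays untouched.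

Step 10
Reactants: 16 2-acylcyclobutanone; 12 prenyl bromide
Product: 17 (2R,4S)-2-[(2E,6S)-3-methoxy-9-methyl-4-methylidene-6-(prop-1-en-2-yl)deca-2,8-dienoyl]-3,3-dimethyl-2,4-bis(3-methylbut-2-en-1-yl)cyclobutan-1-one (acyl group cis to the C7 prenyl group)
Conditions: Cs2CO3, MeCN, 0 °C to rt
Reagents that add atoms: none
Why: C-Alkylation of a β-diketone enolate with an allylic bromide, in which the nearly flat four-membered enolate is shielded on one face by the C7 prenyl group across the ring, so the electrophile should enter anti to it and set C1 as (R).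

Step 11
Reactants: 17 cyclobutanone with the dienone ether tether
Product: 18 (1S,5R,7R)-4-methoxy-8,8-dimethyl-1,7-bis(3-methylbut-2-en-1-yl)-5-[(2S)-5-methyl-2-(prop-1-en-2-yl)hex-4-en-1-yl]bicyclo[3.3.1]non-3-ene-2,9-dione
Conditions: [Rh(cod)2]BF4 (10 mol %), DTBM-SEGPHOS (12 mol %, enantiomer matched to 17), 1,4-dioxane (0.02 M), 80 °C, Ar
Reagents that add atoms: none
Why: Proposed new method: the cationic monovalent rhodium centre, made electron-rich and very bulky by the bisphosphine, should add oxidatively into the strained acyl–carbon bond C9–C7 to give a five-membered acyl(alkyl) ring of trivalent rhodium, the tethered C5=C6 alkene then binds and inserts into the Rh–acyl bond, and C(sp3)–C(sp3) reductive elimination joins C6 to C7 and frees the catalyst, the release of four-ring strain driving the sequence. The closest known reaction type is the rhodium-catalysed cut-and-sew (alkene carboacylation) of cyclobutanones whose alkene hangs from C3, which gives bridged bicyclic ketones; an alkene tethered to the α-carbon combined with cleavage of the distal α′ bond, on a fully substituted 2-acylcyclobutanone, has not been shown. Ring A closes in the insertion step as a 6-exo acyl transfer onto the inner alkene carbon C5, and ring B closes by reductive elimination from the seven-membered rhodacycle Rh–C6–C5–C9–C1–C8–C7. The only new stereocentre, C5, is dictated by C1, since the C2–C3–C4 tether can deliver the alkene to C9 from one face only and a bicyclo[3.3.1] bridge tolerates no other arrangement, while C7 keeps its configuration because oxidative addition and reductive elimination both proceed with retention, which leaves its prenyl group endo. The step needs C9–C7 rather than C9–C1 cleavage, which is secured by quaternary C1 and C8 shielding the C9–C1 bond from the large ligand and by the fact that the fused alternative would have to join C1 to C5 as a third contiguous quaternary carbon; it needs acyl transfer to C5 rather than C6, secured by the tether length (six- against seven-membered ring) and rewarded by a primary Rh–C6 alkyl without β-hydrogen; and it needs the tether alkene to outrun the prenyl and isopropenyl groups, secured by proximity and lower substitution. No aminopyridine co-catalyst is added, because a primary amine would displace the C4 methoxy group, open the non-enolisable 2-acylcyclobutanone by retro-Claisen attack and epimerise C7 through the enamine, and the moderate temperature is meant to hold back decarbonylation and β-hydride loss at C7.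

Step 12
Reactants: 19 3-hydroxybenzoic acid
Product: 20 tert-butyldimethylsilyl 3-(tert-butyldimethylsilyloxy)benzoate
Conditions: TBSCl (2.2 equiv), imidazole, DMF, rt
Reagents that add atoms: tert-butyldimethylsilyl chloride, CC(C)(C)[Si](C)(C)Cl
Why: Imidazole-promoted silylation covers the phenol and the acid in one operation.

Step 13
Reactants: 20 bis-silylated 3-hydroxybenzoic acid
Product: 21 3-(tert-butyldimethylsilyloxy)benzoyl chloride
Conditions: (COCl)2, DMF (cat.), CH2Cl2, 0 °C to rt
Reagents that add atoms: oxalyl chloride, O=C(Cl)C(=O)Cl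
Why: Silyl esters are converted directly into acid chlorides by the Vilsmeier-type reagent from oxalyl chloride and DMF without free HCl, so the aryl silyl ether survives.

Step 14
Reactants: 18 bicyclic C4 methyl enol ether; 21 3-(tert-butyldimethylsilyloxy)benzoyl chloride
Product: 22 (1R,5R,7R)-3-[3-(tert-butyldimethylsilyloxy)benzoyl]-4-methoxy-8,8-dimethyl-1,7-bis(3-methylbut-2-en-1-yl)-5-[(2S)-5-methyl-2-(prop-1-en-2-yl)hex-4-en-1-yl]bicyclo[3.3.1]non-3-ene-2,9-dione
Conditions: 2,2,6,6-tetramethylpiperidine, n-BuLi, THF, −78 °C; 18; then 21, −78 to −40 °C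
Reagents that add atoms: none
Why: Vinylic lithiation of the vinylogous ester at C3, the only acidic C–H now that both bridgeheads are quaternary, followed by acylation with an aroyl chloride is established on methyl enol ethers of bicyclo[3.3.1]nonane-2,4,9-triones and touches no stereocentre.

Step 15
Reactants: 22 O-methyl, O-silyl protected target
Product: 23 CNP0103487.1, (1R,5R,7R)-4-hydroxy-3-(3-hydroxybenzoyl)-8,8-dimethyl-1,7-bis(3-methylbut-2-en-1-yl)-5-[(2S)-5-methyl-2-(prop-1-en-2-yl)hex-4-en-1-yl]bicyclo[3.3.1]non-3-ene-2,9-dione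
Conditions: LiOH·H2O, 1,4-dioxane/H2O, 90 °C; 1 M HCl
Reagents that add atoms: water (delivered as hydroxide by LiOH), O
Why: Saponification of the vinylogous methyl ester by hydroxide addition–elimination at C4, known for O-methyl ethers of this ring system, runs alongside hydroxide cleavage of the aryl silyl ether, and the enolate formed protects the triketone from further attack.

Compound list
1 | (R)-lavandulol, (2R)-5-methyl-2-(prop-1-en-2-yl)hex-4-en-1-ol | C=C(C)[C@@H](CC=C(C)C)CO | starting material
2 | (R)-lavandulyl iodide | C=C(C)[C@@H](CC=C(C)C)CI | intermediate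
3 | methyl acetoacetate | COC(=O)CC(C)=O | starting material
4 | methyl (6R)-9-methyl-3-oxo-6-(prop-1-en-2-yl)dec-8-enoate | C=C(C)[C@@H](CC=C(C)C)CCC(=O)CC(=O)OC | intermediate
5 | methyl (6S)-4-(hydroxymethyl)-9-methyl-3-oxo-6-(prop-1-en-2-yl)dec-8-enoate (epimers at C4; not isolated) | C=C(C)[C@@H](CC=C(C)C)CC(CO)C(=O)CC(=O)OC | intermediate
6 | 5-[(2S)-5-methyl-2-(prop-1-en-2-yl)hex-4-en-1-yl]oxane-2,4-dione (epimers at ring C5) | C=C(C)[C@@H](CC=C(C)C)CC1COC(=O)CC1=O | intermediate
7 | 4-methoxy-5-[(2S)-5-methyl-2-(prop-1-en-2-yl)hex-4-en-1-yl]-5,6-dihydro-2H-pyran-2-one (epimers at ring C5) | C=C(C)[C@@H](CC=C(C)C)CC1COC(=O)C=C1OC | intermediate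
8 | (2E,6S)-3-methoxy-9-methyl-4-methylidene-6-(prop-1-en-2-yl)deca-2,8-dienoic acid | C=C(C)[C@@H](CC=C(C)C)CC(=C)/C(OC)=C\C(=O)O | intermediate
9 | 3,3-dimethylcyclobutanone | CC1(C)CC(=O)C1 | starting material
10 | RAMP, (2R)-1-amino-2-(methoxymethyl)pyrrolidine | COC[C@H]1CCCN1N | starting material
11 | (2R)-N-(3,3-dimethylcyclobutylidene)-2-(methoxymethyl)pyrrolidin-1-amine | COC[C@H]1CCCN1N=C1CC(C)(C)C1 | intermediate
12 | prenyl bromide | CC(C)=CCBr | starting material
13 | (2R)-N-[(2S)-3,3-dimethyl-2-(3-methylbut-2-en-1-yl)cyclobutylidene]-2-(methoxymethyl)pyrrolidin-1-amine | COC[C@H]1CCCN1N=C1CC(C)(C)[C@@H]1CC=C(C)C | intermediate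
14 | (2S)-3,3-dimethyl-2-(3-methylbut-2-en-1-yl)cyclobutan-1-one | O=C1CC(C)(C)[C@@H]1CC=C(C)C | intermediate
15 | (2E,6S)-3-methoxy-9-methyl-4-methylidene-6-(prop-1-en-2-yl)deca-2,8-dienoyl chloride (not isolated) | C=C(C)[C@@H](CC=C(C)C)CC(=C)/C(OC)=C\C(=O)Cl | intermediate
16 | (4S)-2-acyl-3,3-dimethyl-4-prenylcyclobutanone, acyl = (2E,6S)-3-methoxy-9-methyl-4-methylidene-6-(prop-1-en-2-yl)deca-2,8-dienoyl (drawn as the diketone) | C=C(C)[C@@H](CC=C(C)C)CC(=C)/C(OC)=C\C(=O)C1C(=O)[C@@H](CC=C(C)C)C1(C)C | intermediate
17 | (2R,4S)-2-acyl-3,3-dimethyl-2,4-diprenylcyclobutanone, same acyl group, acyl cis to the C7 prenyl group (precursor of the key step) | C=C(C)[C@@H](CC=C(C)C)CC(=C)/C(OC)=C\C(=O)[C@@]1(CC=C(C)C)C(=O)[C@@H](CC=C(C)C)C1(C)C | intermediate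
18 | (1S,5R,7R)-4-methoxy-8,8-dimethyl-1,7-diprenyl-5-[(2S)-lavandulyl]bicyclo[3.3.1]non-3-ene-2,9-dione (product of the key step) | C=C(C)[C@@H](CC=C(C)C)C[C@@]12C[C@@H](CC=C(C)C)C(C)(C)[C@@](CC=C(C)C)(C(=O)C=C1OC)C2=O | intermediate
19 | 3-hydroxybenzoic acid | O=C(O)c1cccc(O)c1 | starting material
20 | tert-butyldimethylsilyl 3-(tert-butyldimethylsilyloxy)benzoate | CC(C)(C)[Si](C)(C)Oc1cccc(C(=O)O[Si](C)(C)C(C)(C)C)c1 | intermediate
21 | 3-(tert-butyldimethylsilyloxy)benzoyl chloride | CC(C)(C)[Si](C)(C)Oc1cccc(C(=O)Cl)c1 | intermediate
22 | (1R,5R,7R)-3-[3-(tert-butyldimethylsilyloxy)benzoyl] derivative of 18 | C=C(C)[C@@H](CC=C(C)C)C[C@@]12C[C@@H](CC=C(C)C)C(C)(C)[C@@](CC=C(C)C)(C(=O)C(C(=O)c3cccc(O[Si](C)(C)C(C)(C)C)c3)=C1OC)C2=O | intermediate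
23 | CNP0103487.1 | C=C(C)[C@@H](CC=C(C)C)C[C@@]12C[C@@H](CC=C(C)C)C(C)(C)[C@@](CC=C(C)C)(C(=O)C(C(=O)c3cccc(O)c3)=C1O)C2=O | target

Total step count: 15. Longest linear sequence: 10 steps (1, 2, 3, 4, 5, 9, 10, 11, 14, 15).

Steps most likely to fail

1. Step 11.
- **What may go wrong.** Rhodium may insert into C9–C1, helped by coordination of the C2 carbonyl, and fused-ring formation or acyl migration to oxygen may follow. The acyl rhodium ring may lose CO, or β-hydride elimination may occur toward the C7 side chain. The catalyst may stall because the other alkenes bind it. Reversible oxa-6π electrocyclisation of the dienone may lower the concentration of reactive substrate.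
- **Fallback.** It uses known chemistry only, sets out from 12 (2 joins later) and comes back at 18. It gives up the cyclobutanone, builds ring B first by carbonyl chemistry and closes ring A last.
- **Ring B.** K2CO3-mediated C-alkylation of pentane-2,4-dione with 12 gives 3-prenylpentane-2,4-dione F1. Aqueous formaldehyde/K2CO3 (hydroxymethylation, retro-Claisen loss of acetate, elimination) gives 6-methyl-3-methylidenehept-5-en-2-one F2. NaOMe-promoted Michael addition and intramolecular Knoevenagel condensation with dimethyl 3-oxopentanedioate give the racemic cyclohexenone diester F3, which already contains C5, C6, C7, C8, C1 and C9. Conjugate addition of Me2CuLi completes the gem-dimethyl group of keto diester F4.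
- **Quaternary centres.** NaH/DMF alkylation of the less hindered C5 with 2, anti to the C7 prenyl group, gives the C5-lavandulyl keto diester F5 after chromatographic removal of the diastereomer with the mirror-image ring. NaH and 12 then alkylate C1, again anti to the C7 prenyl group, to give the fully substituted keto diester F6. Both ester groups thus stand cis to the C7 prenyl group, as the endo series requires.
- **Ring A.** One equivalent of MeLi at −78 °C turns the more accessible C5 ester into the methyl ketone F7. KOt-Bu closes ring A by Dieckmann condensation to give the bicyclic trione F8. Me2SO4/K2CO3 followed by separation of the enol ether regioisomers returns 18.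

2. Step 10.
- **What may go wrong.** O-alkylation may win over C-alkylation at a carbon flanked by quaternary C8, the facial bias from the remote C7 substituent may be too small, and the non-enolisable product may be opened by base.
- **Fallback.** It sets out from 16 and comes back at 17. The SN2 alkylation is replaced by a Tsuji–Trost prenylation with tert-butyl (3-methylbut-2-en-1-yl) carbonate and Pd(PPh3)4 in THF under neutral conditions.
- **Why it should help.** The π-allyl complex of divalent palladium is attacked by the soft diketonate at its less substituted terminus. O-allylation is reversible under zerovalent palladium, so material funnels to the C-prenyl product, and no external base is present. This fallback makes no compound outside the list (entry F0).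

3. Step 9.
- **What may go wrong.** The hindered enolate may be O-acylated, proton exchange between enolate and product may stop the reaction early, and the sensitive acid chloride may decompose.
- **Fallback.** It sets out from 8 (with 14) and comes back at 16, and it forms the C1–C2 bond at the alcohol oxidation level.
- **Sequence.** Coupling of 8 with N,O-dimethylhydroxylamine (EDC, i-Pr2NEt) gives the N-methoxy-N-methylamide F9. i-Bu2AlH at −78 °C gives the (2E)-3-methoxydienal F10. Aldol addition of the kinetic lithium enolate of 14 gives the β-hydroxy ketone F11 as a mixture at the two new centres. Buffered Dess–Martin oxidation (NaHCO3, CH2Cl2) erases both centres and gives 16.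

Further compounds
F1 | step 11 | 3-(3-methylbut-2-en-1-yl)pentane-2,4-dione | CC(=O)C(CC=C(C)C)C(C)=O
F2 | step 11 | 6-methyl-3-methylidenehept-5-en-2-one | CC(=O)C(=C)CC=C(C)C
F3 | step 11 | dimethyl 4-methyl-5-(3-methylbut-2-en-1-yl)-2-oxocyclohex-3-ene-1,3-dicarboxylate (racemic) | COC(=O)C1CC(CC=C(C)C)C(C)=C(C(=O)OC)C1=O
F4 | step 11 | dimethyl 4,4-dimethyl-5-(3-methylbut-2-en-1-yl)-2-oxocyclohexane-1,3-dicarboxylate (racemic) | COC(=O)C1CC(CC=C(C)C)C(C)(C)C(C(=O)OC)C1=O
F5 | step 11 | C5-lavandulyl keto diester (C1 still CH, epimerisable) | C=C(C)[C@@H](CC=C(C)C)C[C@]1(C(=O)OC)C[C@@H](CC=C(C)C)C(C)(C)C(C(=O)OC)C1=O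
F6 | step 11 | C1-prenyl C5-lavandulyl keto diester, both esters cis to the C7 prenyl group | C=C(C)[C@@H](CC=C(C)C)C[C@]1(C(=O)OC)C[C@@H](CC=C(C)C)C(C)(C)[C@@](CC=C(C)C)(C(=O)OC)C1=O
F7 | step 11 | C5-acetyl C1-methoxycarbonyl cyclohexanone | C=C(C)[C@@H](CC=C(C)C)C[C@]1(C(C)=O)C[C@@H](CC=C(C)C)C(C)(C)[C@@](CC=C(C)C)(C(=O)OC)C1=O
F8 | step 11 | 8,8-dimethyl-1,7-diprenyl-5-lavandulylbicyclo[3.3.1]nonane-2,4,9-trione | C=C(C)[C@@H](CC=C(C)C)C[C@@]12C[C@@H](CC=C(C)C)C(C)(C)[C@@](CC=C(C)C)(C(=O)CC1=O)C2=O
F0 | step 10 | none | none
F9 | step 9 | (2E,6S)-N,3-dimethoxy-N,9-dimethyl-4-methylidene-6-(prop-1-en-2-yl)deca-2,8-dienamide | C=C(C)[C@@H](CC=C(C)C)CC(=C)/C(OC)=C\C(=O)N(C)OC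
F10 | step 9 | (2E,6S)-3-methoxy-9-methyl-4-methylidene-6-(prop-1-en-2-yl)deca-2,8-dienal | C=C(C)[C@@H](CC=C(C)C)CC(=C)/C(OC)=C\C=O
F11 | step 9 | aldol adduct of 14 and F10 (carbinol carbon and C1 undefined) | C=C(C)[C@@H](CC=C(C)C)CC(=C)/C(OC)=C\C(O)C1C(=O)[C@@H](CC=C(C)C)C1(C)C
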